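**Strategy.** All three flavan units derive from one monomer, so the C3–C4 bond of ring C in the top unit is made at the monomer stage. Ring-closing metathesis between a 1-benzyloxyvinyl group on C2 and the ortho vinyl group of ring A closes the pyran ring as a 3-benzyloxy-2H-chromene in one operation. The step exploits that C3 bears oxygen and C4 is benzylic to ring A: the resulting enol ether C3=C4 then accepts H (C3) and OH (C4) anti to the C2 aryl group, giving the 2,3-cis pattern. The precursor is an acyclic diene ether with C2 already set. Thioether-activated units are finally joined C4→C6.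

Key step: step 6

Remark: flavan numbering is used (O1, C2, C3, C4, C4a–C8a; ring A = benzo ring, ring B = 4-oxyphenyl on C2, ring C = pyran ring); α is the face of ring C that carries the C2 aryl group, β the opposite face.

Step 1
Reactants: 1 2,3,4-trihydroxybenzaldehyde
Product: 2 3,4-bis(benzyloxy)-2-hydroxybenzaldehyde
Conditions: BnBr (2.1 equiv), K2CO3 (2.1 equiv), DMF, rt
Reagents that add atoms: benzyl bromide, BrCc1ccccc1
Why: Williamson etherification, in which the 2-OH, hydrogen-bonded to the aldehyde, is the least reactive hydroxyl, so the 4- and 3-OH should be benzylated first.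

Step 2
Reactants: 3 1-(benzyloxy)-4-bromobenzene; 4 dibenzyl oxalate
Product: 6 benzyl 2-[4-(benzyloxy)phenyl]-2-oxoacetate, via aryl Grignard reagent 5 (not isolated)
Conditions: Mg, THF, reflux; then added to 4 (2 equiv), THF, −78 °C; aq. NH4Cl
Reagents that add atoms: none
Why: Grignard mono-acylation of an oxalate diester, in which the tetrahedral adduct persists at −78 °C and so should prevent a second addition.

Step 3
Reactants: 6 benzyl 2-[4-(benzyloxy)phenyl]-2-oxoacetate
Product: 7 benzyl (2S)-2-[4-(benzyloxy)phenyl]-2-hydroxyacetate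
Conditions: RuCl[(R,R)-TsDPEN](p-cymene) (1 mol %), HCO2H/Et3N (5:2), DMF, rt
Reagents that add atoms: none
Why: Noyori asymmetric transfer hydrogenation of an aryl α-keto ester, in which the catalyst sets the stereocentre; the (R,R) complex is the antipode expected to give the (S)-alcohol if the aryl group is recognised as in aryl ketone reductions.

Step 4
Reactants: 2 3,4-bis(benzyloxy)-2-hydroxybenzaldehyde; 7 benzyl (2S)-2-[4-(benzyloxy)phenyl]-2-hydroxyacetate
Product: 8 benzyl (2R)-2-[2,3-bis(benzyloxy)-6-formylphenoxy]-2-[4-(benzyloxy)phenyl]acetate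
Conditions: PPh3, DIAD, THF, 0 °C → rt
Reagents that add atoms: none
Why: Mitsunobu etherification of an acidic phenol with an α-hydroxy ester, in which SN2 inversion at the α-carbonyl benzylic carbon should turn (S)-7 into the (R)-ether, the future C2.

Step 5
Reactants: 8 benzyl (2R)-2-[2,3-bis(benzyloxy)-6-formylphenoxy]-2-[4-(benzyloxy)phenyl]acetate
Product: 9 1,2-bis(benzyloxy)-3-{[(1R)-2-(benzyloxy)-1-[4-(benzyloxy)phenyl]prop-2-en-1-yl]oxy}-4-ethenylbenzene
Conditions: Cp2TiMe2 (4 equiv), toluene/THF, 70 °C, dark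
Reagents that add atoms: dimethyltitanocene (Petasis reagent), C[Ti](C)(C1C=CC=C1)C1C=CC=C1
Why: Petasis methylenation through Cp2Ti=CH2 should convert the aldehyde into the styrene and the ester into the 1-benzyloxyvinyl ether under non-basic conditions, so the acidic C2–H is not epimerised.

Step 6
Reactants: 9 1,2-bis(benzyloxy)-3-{[(1R)-2-(benzyloxy)-1-[4-(benzyloxy)phenyl]prop-2-en-1-yl]oxy}-4-ethenylbenzene
Product: 10 (2R)-3,7,8-tris(benzyloxy)-2-[4-(benzyloxy)phenyl]-2H-chromene
Conditions: second-generation Grubbs catalyst (5 mol %), 1,4-benzoquinone (10 mol %), toluene, 60 °C, argon sparge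
Reagents that add atoms: none
Why: Ring-closing olefin metathesis by the Chauvin mechanism: the ruthenium benzylidene formed at the styrene of ring A undergoes intramolecular [2+2] cycloaddition with the 1,1-disubstituted enol ether, and cycloreversion releases ethylene and the ring. The closest known reaction types are the RCM of olefinic enol ethers to cyclic enol ethers and of O-allyl 2-vinylphenols to 2H-chromenes. The six-membered ring C is closed by metathesis of the two terminal alkenes so that the new C3=C4 bond is endocyclic. No stereocentre is formed; C2 (R) is untouched, and its aryl group, pseudo-axial next to the C3 benzyloxy group, is the element that will direct the following hydroboration. The step needs initiation at the styrene and not at the electron-rich enol ether (which would give a Fischer carbene), and no migration of the enol ether double bond towards C2; the more accessible monosubstituted styrene, removal of ethylene and the benzoquinone hydride scavenger should secure this.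

Step 7
Reactants: 10 (2R)-3,7,8-tris(benzyloxy)-2-[4-(benzyloxy)phenyl]-2H-chromene
Product: 12 (2R,3R,4S)-3,7,8-tris(benzyloxy)-2-[4-(benzyloxy)phenyl]chroman-4-ol (2,3-cis-3,4-trans), via alkylborane 11 (not isolated)
Conditions: BH3·THF (1.5 equiv), THF, 0 °C; then NaOH, H2O2, 0 °C
Reagents that add atoms: hydrogen peroxide, OO
Why: Hydroboration–oxidation of a cyclic enol ether, in which boron should add to C4 (β to the enol ether oxygen, the less substituted carbon) and H to C3 on the β face opposite the C2 aryl group, so that oxidation with retention gives 3α-OBn (cis to the aryl group) and 4β-OH.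

Step 8
Reactants: 12 (2R,3R,4S)-3,7,8-tris(benzyloxy)-2-[4-(benzyloxy)phenyl]chroman-4-ol
Product: 13 (2R,3S,4S)-3,7,8-tris(benzyloxy)-2-[4-(benzyloxy)phenyl]-4-(benzylsulfanyl)chromane (4β-thioether; same spatial arrangement as 12)
Conditions: BnSH (5 equiv), ZnI2 (0.2 equiv), CH2Cl2, 0 °C
Reagents that add atoms: benzyl mercaptan, SCc1ccccc1
Why: Lewis-acid-catalysed SN1 thiolysis of the flavan-4-ol through the C4 cation (stabilised by the para 7-benzyloxy group), the excess thiol outrunning self-alkylation and entering trans to the 3-benzyloxy group.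

Step 9
Reactants: 12 (2R,3R,4S)-3,7,8-tris(benzyloxy)-2-[4-(benzyloxy)phenyl]chroman-4-ol
Product: 14 (2R,3S)-3,7,8-tris(benzyloxy)-2-[4-(benzyloxy)phenyl]chroman-4-one (2,3-cis)
Conditions: DMP, pyridine, CH2Cl2, 0 °C → rt
Reagents that add atoms: none
Why: Dess–Martin oxidation of the benzylic alcohol under buffered, non-enolising conditions should leave the 2,3-cis relationship at C3 intact.

Step 10
Reactants: 14 (2R,3S)-3,7,8-tris(benzyloxy)-2-[4-(benzyloxy)phenyl]chroman-4-one
Product: 15 (2R,3R,4R)-3,7,8-tris(benzyloxy)-2-[4-(benzyloxy)phenyl]chroman-4-ol (2,3-cis-3,4-cis)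
Conditions: NaBH4, CeCl3·7H2O, MeOH/THF, −40 °C
Reagents that add atoms: none
Why: Luche reduction, in which hydride should attack C4 from the open β face, anti to the axial 3-benzyloxy group (Felkin–Anh), giving the 4α-alcohol cis to O3.

Step 11
Reactants: 15 (2R,3R,4R)-3,7,8-tris(benzyloxy)-2-[4-(benzyloxy)phenyl]chroman-4-ol
Product: 16 (2R,3R,4R)-3,4,7,8-tetrakis(benzyloxy)-2-[4-(benzyloxy)phenyl]chromane
Conditions: NaH, BnBr, Bu4NI (cat.), DMF, 0 °C → rt
Reagents that add atoms: benzyl bromide, BrCc1ccccc1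
Why: Williamson benzylation caps the 4α-OH, so the lower unit carries no free hydroxyl that could be O-alkylated in the couplings.

Step 12
Reactants: 13 (2R,3S,4S)-4-(benzylsulfanyl) electrophile; 16 (2R,3R,4R)-3,4,7,8-tetrakis(benzyloxy)-2-[4-(benzyloxy)phenyl]chromane
Product: 17 nona-O-benzyl-epioritin-(4β→6)-epioritin-4α-ol (upper unit 2,3-cis-3,4-trans, its C4 bonded to C6 of the all-cis lower unit)
Conditions: AgBF4 (2.5 equiv), 2,6-di-tert-butyl-4-methylpyridine, THF, 0 °C; 16 (3 equiv), 13 added slowly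
Reagents that add atoms: none
Why: Thiophilic activation of the 4-thioether gives the C4 cation for a Friedel–Crafts interflavanyl coupling at C6 of 16 (para to O1, ortho to the 7-benzyloxy group, less hindered than C5), with attack on the β face anti to the 3-benzyloxy and C2 aryl groups setting the new C4 centre as 4β.

Step 13
Reactants: 13 (2R,3S,4S)-4-(benzylsulfanyl) electrophile; 17 nona-O-benzyl dimer
Product: 18 trideca-O-benzyl-epioritin-(4β→6)-epioritin-(4β→6)-epioritin-4α-ol
Conditions: AgBF4 (2.5 equiv), 2,6-di-tert-butyl-4-methylpyridine, THF, 0 °C; 13 (1.2 equiv) added slowly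
Reagents that add atoms: none
Why: The same silver-promoted Friedel–Crafts coupling, in which the only free C6 position of 17 is that of its upper unit and attack anti to the 3-benzyloxy group should again give the 4β (3,4-trans) linkage.

Step 14
Reactants: 18 trideca-O-benzyl trimer
Product: 19 epioritin-(4β→6)-epioritin-(4β→6)-epioritin-4α-ol (target)
Conditions: H2 (1 atm), Pd(OH)2/C, THF/MeOH, rt
Reagents that add atoms: none
Why: Hydrogenolysis of all thirteen benzyl ethers under neutral conditions, in which the O–CH2Ph bonds should cleave faster than the ring C4–O bond and the interflavanyl C–C bonds are inert, so no stereocentre is touched.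

**Compound list**

1 | 2,3,4-trihydroxybenzaldehyde | O=Cc1ccc(O)c(O)c1O | starting material
2 | 3,4-bis(benzyloxy)-2-hydroxybenzaldehyde | O=Cc1ccc(OCc2ccccc2)c(OCc2ccccc2)c1O | intermediate
3 | 1-(benzyloxy)-4-bromobenzene | Brc1ccc(OCc2ccccc2)cc1 | starting material
4 | dibenzyl oxalate | O=C(OCc1ccccc1)C(=O)OCc1ccccc1 | starting material
5 | [4-(benzyloxy)phenyl]magnesium bromide | Br[Mg]c1ccc(OCc2ccccc2)cc1 | intermediate (not isolated)
6 | benzyl 2-[4-(benzyloxy)phenyl]-2-oxoacetate | O=C(C(=O)OCc1ccccc1)c1ccc(OCc2ccccc2)cc1 | intermediate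
7 | benzyl (2S)-2-[4-(benzyloxy)phenyl]-2-hydroxyacetate | O[C@@H](c1ccc(OCc2ccccc2)cc1)C(=O)OCc1ccccc1 | intermediate
8 | benzyl (2R)-2-[2,3-bis(benzyloxy)-6-formylphenoxy]-2-[4-(benzyloxy)phenyl]acetate | O=Cc1ccc(OCc2ccccc2)c(OCc2ccccc2)c1O[C@H](c1ccc(OCc2ccccc2)cc1)C(=O)OCc1ccccc1 | intermediate
9 | 1,2-bis(benzyloxy)-3-{[(1R)-2-(benzyloxy)-1-[4-(benzyloxy)phenyl]prop-2-en-1-yl]oxy}-4-ethenylbenzene | C=Cc1ccc(OCc2ccccc2)c(OCc2ccccc2)c1O[C@H](c1ccc(OCc2ccccc2)cc1)C(=C)OCc1ccccc1 | intermediate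
10 | (2R)-3,7,8-tris(benzyloxy)-2-[4-(benzyloxy)phenyl]-2H-chromene | c1cc2c(c(OCc3ccccc3)c1OCc1ccccc1)O[C@H](c1ccc(OCc3ccccc3)cc1)C(OCc1ccccc1)=C2 | intermediate
11 | [(2R,3R,4S)-3,7,8-tris(benzyloxy)-2-[4-(benzyloxy)phenyl]chroman-4-yl]borane | c1cc2c(c(OCc3ccccc3)c1OCc1ccccc1)O[C@H](c1ccc(OCc3ccccc3)cc1)[C@H](OCc1ccccc1)[C@H]2B | intermediate (not isolated)
12 | (2R,3R,4S)-3,7,8-tris(benzyloxy)-2-[4-(benzyloxy)phenyl]chroman-4-ol | c1cc2c(c(OCc3ccccc3)c1OCc1ccccc1)O[C@H](c1ccc(OCc3ccccc3)cc1)[C@H](OCc1ccccc1)[C@H]2O | intermediate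
13 | (2R,3S,4S)-3,7,8-tris(benzyloxy)-2-[4-(benzyloxy)phenyl]-4-(benzylsulfanyl)chromane | c1cc2c(c(OCc3ccccc3)c1OCc1ccccc1)O[C@H](c1ccc(OCc3ccccc3)cc1)[C@H](OCc1ccccc1)[C@H]2SCc1ccccc1 | intermediate
14 | (2R,3S)-3,7,8-tris(benzyloxy)-2-[4-(benzyloxy)phenyl]chroman-4-one | c1cc2c(c(OCc3ccccc3)c1OCc1ccccc1)O[C@H](c1ccc(OCc3ccccc3)cc1)[C@H](OCc1ccccc1)C2=O | intermediate
15 | (2R,3R,4R)-3,7,8-tris(benzyloxy)-2-[4-(benzyloxy)phenyl]chroman-4-ol | c1cc2c(c(OCc3ccccc3)c1OCc1ccccc1)O[C@H](c1ccc(OCc3ccccc3)cc1)[C@H](OCc1ccccc1)[C@@H]2O | intermediate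
16 | (2R,3R,4R)-3,4,7,8-tetrakis(benzyloxy)-2-[4-(benzyloxy)phenyl]chromane | c1cc2c(c(OCc3ccccc3)c1OCc1ccccc1)O[C@H](c1ccc(OCc3ccccc3)cc1)[C@H](OCc1ccccc1)[C@@H]2OCc1ccccc1 | intermediate
17 | nona-O-benzyl-epioritin-(4β→6)-epioritin-4α-ol | c1cc2c(c(OCc5ccccc5)c1OCc5ccccc5)O[C@H](c1ccc(OCc5ccccc5)cc1)[C@H](OCc5ccccc5)[C@H]2c1cc2c(c(OCc5ccccc5)c1OCc5ccccc5)O[C@H](c1ccc(OCc5ccccc5)cc1)[C@H](OCc5ccccc5)[C@@H]2OCc5ccccc5 | intermediate
18 | trideca-O-benzyl-epioritin-(4β→6)-epioritin-(4β→6)-epioritin-4α-ol | O(Cc5ccccc5)c1ccc([C@H]2Oc3c(ccc(OCc5ccccc5)c3OCc5ccccc5)[C@H](c3cc4c(c(OCc5ccccc5)c3OCc5ccccc5)O[C@H](c3ccc(OCc5ccccc5)cc3)[C@H](OCc5ccccc5)[C@H]4c3cc4c(c(OCc5ccccc5)c3OCc5ccccc5)O[C@H](c3ccc(OCc5ccccc5)cc3)[C@H](OCc5ccccc5)[C@@H]4OCc5ccccc5)[C@H]2OCc5ccccc5)cc1 | intermediate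
19 | epioritin-(4β→6)-epioritin-(4β→6)-epioritin-4α-ol (CNP0140823.1) | Oc1ccc([C@H]2Oc3c(ccc(O)c3O)[C@H](c3cc4c(c(O)c3O)O[C@H](c3ccc(O)cc3)[C@H](O)[C@H]4c3cc4c(c(O)c3O)O[C@H](c3ccc(O)cc3)[C@H](O)[C@@H]4O)[C@H]2O)cc1 | target

**Total step count:** 14.
**Longest linear sequence:** 12 steps (3 → 6 → 7 → 8 → 9 → 10 → 12 → 14 → 15 → 16 → 17 → 18 → 19; steps 2–7, 9–11, 12–14).

**Steps most likely to fail, with fallbacks**

Step 13. The nucleophile 17 cannot be used in large excess, so self-alkylation of the electrophile (its own ring A is about as nucleophilic as that of 17) and chain growth beyond the trimer may compete. The fallback caps the electrophile. It sets out from 12, which is brominated at C6 (NBS, CH2Cl2, −78 °C) to the 6-bromo alcohol F1. F1 is converted with BnSH and ZnI2 into the 6-bromo thioether F2. F2 can no longer act as a nucleophile and is coupled with 17 (AgBF4) to the bromo trimer F3. Hydrogenolysis over Pd(OH)2/C in the presence of Et3N removes the bromine together with the benzyl groups, and the route comes back at 19.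

Step 6. The catalyst may be lost as a Fischer carbene at the enol ether, and the enol ether double bond may migrate or hydrolyse before ring closure. The fallback replaces ruthenium olefin metathesis by a stoichiometric titanium carbonyl–olefin metathesis. It sets out from 2, which is methylenated (Ph3P=CH2, 2.2 equiv, THF) to 3,4-bis(benzyloxy)-2-vinylphenol F4. Mitsunobu coupling of F4 with 7 gives the styrene ester F5. A Takai–Utimoto titanium ethylidene (TiCl4, TMEDA, Zn, PbCl2 cat., CH3CHBr2, THF) then effects the olefinic-ester cyclisation, forming the same C3=C4 bond, and the route comes back at 10.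

Step 7. The β-benzyloxy alkylborane may eliminate, or boron may add with poor regiocontrol. The fallback sets C3 by hydride reduction and C4 by benzylic oxidation. It sets out from 10, which is hydrolysed (aqueous oxalic acid, THF) to the flavan-3-one F6. Reduction with LiBH(s-Bu)3 at −78 °C, from the face opposite the C2 aryl group, gives the 2,3-cis alcohol F7. Benzylation (NaH, BnBr) gives the tetra-O-benzyl flavan F8. Oxidation at C4 with DDQ in wet CH2Cl2, water entering trans to the 3-benzyloxy group, brings the route back at 12.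

**Further compounds**

F1 | step 13 | (2R,3R,4S)-6-bromo-3,7,8-tris(benzyloxy)-2-[4-(benzyloxy)phenyl]chroman-4-ol | Brc1cc2c(c(OCc3ccccc3)c1OCc1ccccc1)O[C@H](c1ccc(OCc3ccccc3)cc1)[C@H](OCc1ccccc1)[C@H]2O
F2 | step 13 | (2R,3S,4S)-6-bromo-3,7,8-tris(benzyloxy)-2-[4-(benzyloxy)phenyl]-4-(benzylsulfanyl)chromane | Brc1cc2c(c(OCc3ccccc3)c1OCc1ccccc1)O[C@H](c1ccc(OCc3ccccc3)cc1)[C@H](OCc1ccccc1)[C@H]2SCc1ccccc1
F3 | step 13 | trideca-O-benzyl trimer 18 with bromine at C6 of the upper unit | O(Cc5ccccc5)c1ccc([C@H]2Oc3c(cc(Br)c(OCc5ccccc5)c3OCc5ccccc5)[C@H](c3cc4c(c(OCc5ccccc5)c3OCc5ccccc5)O[C@H](c3ccc(OCc5ccccc5)cc3)[C@H](OCc5ccccc5)[C@H]4c3cc4c(c(OCc5ccccc5)c3OCc5ccccc5)O[C@H](c3ccc(OCc5ccccc5)cc3)[C@H](OCc5ccccc5)[C@@H]4OCc5ccccc5)[C@H]2OCc5ccccc5)cc1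
F4 | step 6 | 3,4-bis(benzyloxy)-2-vinylphenol | C=Cc1ccc(OCc2ccccc2)c(OCc2ccccc2)c1O
F5 | step 6 | benzyl (2R)-2-[2,3-bis(benzyloxy)-6-ethenylphenoxy]-2-[4-(benzyloxy)phenyl]acetate | C=Cc1ccc(OCc2ccccc2)c(OCc2ccccc2)c1O[C@H](c1ccc(OCc2ccccc2)cc1)C(=O)OCc1ccccc1
F6 | step 7 | (2R)-7,8-bis(benzyloxy)-2-[4-(benzyloxy)phenyl]chroman-3-one | c1cc2c(c(OCc3ccccc3)c1OCc1ccccc1)O[C@H](c1ccc(OCc3ccccc3)cc1)C(=O)C2
F7 | step 7 | (2R,3R)-7,8-bis(benzyloxy)-2-[4-(benzyloxy)phenyl]chroman-3-ol | c1cc2c(c(OCc3ccccc3)c1OCc1ccccc1)O[C@H](c1ccc(OCc3ccccc3)cc1)[C@H](O)C2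
F8 | step 7 | (2R,3R)-3,7,8-tris(benzyloxy)-2-[4-(benzyloxy)phenyl]chromane | c1cc2c(c(OCc3ccccc3)c1OCc1ccccc1)O[C@H](c1ccc(OCc3ccccc3)cc1)[C@H](OCc1ccccc1)C2
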